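**Retrosynthetic overview**

1. The target (20) comes from its silyl ether 19, and 19 from the open-chain aryl bromide 15. Ring B is closed last, through the C8a–C1 bond, by halogen–lithium exchange, intramolecular borate formation, 1,2-aryl shift from boron to carbon and oxidation.
2. The enabling feature is that C1 is a benzylic carbinol carbon bonded to arene carbon C8a of ring A, which is the product pattern of a stereospecific boron-to-carbon aryl shift followed by C–B oxidation. C8a lies ortho to the C4-bearing carbon C4a but meta to the C5 methoxy group, where Friedel–Crafts closure is electronically mismatched and outcompeted by C2′ of the naphthalene, so C8a is addressed as an aryllithium made from a bromide.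
3. Compound 15 comes from Matteson homologation of the C2 boronic ester 13 (C1 from CH2Cl2, configuration from (−)-pinanediol), and 13 from hydroboration of the vinyl group of 11.
4. The C4 stereocenter comes from enantioselective vinylboronate addition (C4–C3 bond) to an ortho-quinone methide that uses the later C5 oxygen of ring A. The C4–C4a bond comes from an ortho-lithiated 3-bromophenol ether and naphthaldehyde 4, itself made from symmetric 1,8-dimethoxynaphthalene.
5. Ring order: rings A, C and D are bought as arenes; ring B is the only ring formed, in step 10.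

Key step: step 10

Remark on the chemistry: locants follow the tetralin numbering of the target (C1 carbinol, C4 naphthyl-bearing carbon, C4a and C8a ring fusion, C5 methoxy carbon; ring A anisole ring, ring B saturated ring, rings C and D the naphthalene, primed locants). In step 6 the (R)-biphenol is assumed to deliver the vinyl group to the face that gives (S)-C4; if the first run shows the opposite sense, its antipode is used.

**Route**

Step 1
Reactants: 1 1,8-dimethoxynaphthalene
Product: 2 4,5-dimethoxynaphthalene-1-carbaldehyde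
Conditions: POCl3, DMF, 0 °C to 80 °C; then aqueous NaOAc
Reagents that add atoms: N,N-dimethylformamide, CN(C)C=O; water, O
Why: Vilsmeier–Haack formylation attacks the position para to a methoxy group, and because the two para positions of symmetric 1 are equivalent only one aldehyde can form.

Step 2
Reactants: 2 4,5-dimethoxynaphthalene-1-carbaldehyde
Product: 3 4-hydroxy-5-methoxynaphthalene-1-carbaldehyde
Conditions: NaSEt, DMF, 110 °C; then dilute HCl
Reagents that add atoms: none
Why: Nucleophilic (SN2) demethylation by thiolate should select the methoxy group para to the formyl group, whose aryloxide is a vinylogous carboxylate and the better leaving group, and leave the C5 ether on the other ring.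

Step 3
Reactants: 3 4-hydroxy-5-methoxynaphthalene-1-carbaldehyde
Product: 4 5-methoxy-4-(triisopropylsilyloxy)naphthalene-1-carbaldehyde
Conditions: TIPSOTf, 2,6-lutidine, CH2Cl2, 0 °C to rt
Reagents that add atoms: triisopropylsilyl trifluoromethanesulfonate, CC(C)[Si](C(C)C)(C(C)C)OS(=O)(=O)C(F)(F)F
Why: Silylation of the acidic, peri-hindered naphthol with the silyl triflate gives an ether that should survive the organolithium, acid and carbenoid steps and is removed by fluoride at the end.

Step 4
Reactants: 5 1-bromo-3-(methoxymethoxy)benzene; 4 5-methoxy-4-(triisopropylsilyloxy)naphthalene-1-carbaldehyde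
Product: 7 racemic [2-bromo-6-(methoxymethoxy)phenyl][5-methoxy-4-(triisopropylsilyloxy)naphthalen-1-yl]methanol, via aryllithium 6 (not isolated)
Conditions: LDA, THF, −78 °C; then 4, −78 °C; H2O
Reagents that add atoms: none
Why: Directed ortho-metalation removes the proton flanked by bromine and the methoxymethoxy group, and the aryllithium, kept at −78 °C so that it does not lose LiBr, adds to the aldehyde to form the C4–C4a bond (the carbinol stereocenter is erased in step 6).

Step 5
Reactants: 7 racemic [2-bromo-6-(methoxymethoxy)phenyl][5-methoxy-4-(triisopropylsilyloxy)naphthalen-1-yl]methanol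
Product: 8 racemic 3-bromo-2-{methoxy[5-methoxy-4-(triisopropylsilyloxy)naphthalen-1-yl]methyl}phenol
Conditions: HCl (0.5 M), MeOH/THF, 0 °C to rt
Reagents that add atoms: methanol, CO
Why: Acid-catalysed acetal cleavage frees the phenol and SN1 solvolysis of the doubly activated benzhydrol gives the methyl ether, the ortho-quinone methide precursor, while the aryl silyl ether should tolerate dilute methanolic acid.

Step 6
Reactants: 8 racemic 3-bromo-2-{methoxy[5-methoxy-4-(triisopropylsilyloxy)naphthalen-1-yl]methyl}phenol
Product: 10 3-bromo-2-{(1S)-1-[5-methoxy-4-(triisopropylsilyloxy)naphthalen-1-yl]prop-2-en-1-yl}phenol, via ortho-quinone methide 9 (not isolated)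
Conditions: (R)-3,3′-Br2-BINOL (15 mol %), dibutyl vinylboronate, 4 Å molecular sieves, PhCF3, 45 °C
Reagents that add atoms: dibutyl vinylboronate, C=CB(OCCCC)OCCCC
Why: Chiral-biphenol-catalysed enantioselective addition of an alkenylboronate to an ortho-quinone methide generated in situ, in which the quinone methide oxygen binds boron and the vinyl group is delivered to one face of the exocyclic C=C, should set C4 as (S), with both enantiomers of 8 converging through the planar intermediate.

Step 7
Reactants: 10 3-bromo-2-{(1S)-1-[5-methoxy-4-(triisopropylsilyloxy)naphthalen-1-yl]prop-2-en-1-yl}phenol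
Product: 11 1-bromo-3-methoxy-2-{(1S)-1-[5-methoxy-4-(triisopropylsilyloxy)naphthalen-1-yl]prop-2-en-1-yl}benzene
Conditions: MeI, K2CO3, acetone, 50 °C
Reagents that add atoms: iodomethane, CI
Why: Williamson methylation of the only free phenol turns the activating hydroxyl into the C5 methoxy group of ring A, and K2CO3 is too weak a base to deprotonate the allylic diarylmethine.

Step 8
Reactants: 11 1-bromo-3-methoxy-2-{(1S)-1-[5-methoxy-4-(triisopropylsilyloxy)naphthalen-1-yl]prop-2-en-1-yl}benzene
Product: 13 (−)-pinanediol {(3S)-3-(2-bromo-6-methoxyphenyl)-3-[5-methoxy-4-(triisopropylsilyloxy)naphthalen-1-yl]propyl}boronate, via catechol boronic ester 12 (not isolated)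
Conditions: catecholborane, RhCl(PPh3)3 (2 mol %), THF, rt; then (−)-pinanediol, rt
Reagents that add atoms: catecholborane, B1Oc2ccccc2O1; (1R,2R,3S,5R)-(−)-pinanediol, O[C@H]1C[C@H]2C[C@H](C2(C)C)[C@@]1(C)O
Why: Rhodium-catalysed anti-Markovnikov hydroboration of the terminal alkene, followed by transesterification of the labile catechol ester, places boron with its chiral director on C2 without touching C4 or the aryl bromide.

Step 9
Reactants: 13 (−)-pinanediol {(3S)-3-(2-bromo-6-methoxyphenyl)-3-[5-methoxy-4-(triisopropylsilyloxy)naphthalen-1-yl]propyl}boronate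
Product: 15 (−)-pinanediol {(1R,4S)-4-(2-bromo-6-methoxyphenyl)-1-chloro-4-[5-methoxy-4-(triisopropylsilyloxy)naphthalen-1-yl]butyl}boronate, via dichloromethyl borate 14 (not isolated)
Conditions: CH2Cl2, n-BuLi, THF, −100 °C (LiCHCl2 pre-formed); then 13; ZnCl2, −100 °C to rt
Reagents that add atoms: dichloromethane, ClCCl
Why: Matteson homologation, in which LiCHCl2 adds to boron and ZnCl2-promoted 1,2-migration of the C2 alkyl group displaces one chloride under control of the pinanediol ester, should give the (1R)-α-chloroboronic ester, and pre-forming the carbenoid keeps butyllithium away from the aryl bromide.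

Step 10
Reactants: 15 (−)-pinanediol {(1R,4S)-4-(2-bromo-6-methoxyphenyl)-1-chloro-4-[5-methoxy-4-(triisopropylsilyloxy)naphthalen-1-yl]butyl}boronate
Product: 19 (1S,4S)-5-methoxy-4-[5-methoxy-4-(triisopropylsilyloxy)naphthalen-1-yl]-1,2,3,4-tetrahydronaphthalen-1-ol, via aryllithium 16 (not isolated), via cyclic borate 17 (not isolated), via benzylic boronic ester 18 (not isolated)
Conditions: t-BuLi (2.1 equiv), THF/Et2O (0.01 M), −100 °C, then warm to rt; then 30% H2O2, 2 M NaOH, 0 °C
Reagents that add atoms: hydrogen peroxide, OO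
Why: Proposed new method: t-BuLi should exchange the C8a bromine for lithium at −100 °C faster than it adds to the hindered pinanediol boronic ester, the aryllithium 16 is trapped by the tethered boron as the 7-membered cyclic borate 17, and on warming the C8a aryl group migrates from boron to C1 with loss of chloride (1,2-metallate rearrangement), which expels boron from the ring and contracts it to the six-membered ring B of 18; alkaline H2O2 then converts C1–B into C1–OH. The closest known reaction types are the Matteson substitution of α-chloroboronic esters by aryllithium or aryl Grignard reagents, the Parham cyclization (halogen–lithium exchange next to an internal electrophile) and the oxidation of benzylic boronic esters; new is only their intramolecular, ring-contracting combination. Ring B closes in two events, a 7-exo attack of carbon on boron and then a 7-to-6 ring contraction that is formally a 6-exo-tet substitution at C1. C1 is the only new stereocenter and is controlled by the substrate, because the 1,2-shift inverts C1 and the oxidation retains it, so the (1R)-chloride set by pinanediol in step 9 should give the (1S)-alcohol cis to the C4 naphthyl group without reliance on 1,4-induction; C4 is a spectator. The step needs site selectivity for C8a (meta to the methoxy group and otherwise outcompeted by C2′ of the naphthalene), which the bromine atom secures, and it needs exchange and cyclization to outrun attack of t-BuLi on boron and intermolecular borate formation, which low temperature, the bulk of both partners and high dilution should secure.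

Step 11
Reactants: 19 (1S,4S)-5-methoxy-4-[5-methoxy-4-(triisopropylsilyloxy)naphthalen-1-yl]-1,2,3,4-tetrahydronaphthalen-1-ol
Product: 20 (1S,4S)-4-(4-hydroxy-5-methoxynaphthalen-1-yl)-5-methoxy-1,2,3,4-tetrahydronaphthalen-1-ol
Conditions: TBAF, AcOH, THF, 0 °C
Reagents that add atoms: none
Why: Fluoride-mediated desilylation frees the naphthol, and acetic acid buffering should keep the electron-rich naphtholate from oxidation and leave the benzylic alcohol and both stereocenters untouched.

**Compound list**

1 | 1,8-dimethoxynaphthalene | COc1cccc2cccc(OC)c12 | starting material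
2 | 4,5-dimethoxynaphthalene-1-carbaldehyde | O=Cc1ccc(OC)c2c(OC)cccc12 | intermediate
3 | 4-hydroxy-5-methoxynaphthalene-1-carbaldehyde | O=Cc1ccc(O)c2c(OC)cccc12 | intermediate
4 | 5-methoxy-4-(triisopropylsilyloxy)naphthalene-1-carbaldehyde | O=Cc1ccc(O[Si](C(C)C)(C(C)C)C(C)C)c2c(OC)cccc12 | intermediate
5 | 1-bromo-3-(methoxymethoxy)benzene | COCOc1cccc(Br)c1 | starting material
6 | [2-bromo-6-(methoxymethoxy)phenyl]lithium | COCOc1cccc(Br)c1[Li] | intermediate
7 | racemic [2-bromo-6-(methoxymethoxy)phenyl][5-methoxy-4-(triisopropylsilyloxy)naphthalen-1-yl]methanol | COCOc1cccc(Br)c1C(O)c1ccc(O[Si](C(C)C)(C(C)C)C(C)C)c2c(OC)cccc12 | intermediate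
8 | racemic 3-bromo-2-{methoxy[5-methoxy-4-(triisopropylsilyloxy)naphthalen-1-yl]methyl}phenol | COC(c1c(O)cccc1Br)c1ccc(O[Si](C(C)C)(C(C)C)C(C)C)c2c(OC)cccc12 | intermediate
9 | 3-bromo-2-{[5-methoxy-4-(triisopropylsilyloxy)naphthalen-1-yl]methylidene}cyclohexa-3,5-dien-1-one (ortho-quinone methide) | O=C1C=CC=C(Br)C1=Cc1ccc(O[Si](C(C)C)(C(C)C)C(C)C)c2c(OC)cccc12 | intermediate
10 | 3-bromo-2-{(1S)-1-[5-methoxy-4-(triisopropylsilyloxy)naphthalen-1-yl]prop-2-en-1-yl}phenol | Oc1cccc(Br)c1[C@@H](C=C)c1ccc(O[Si](C(C)C)(C(C)C)C(C)C)c2c(OC)cccc12 | intermediate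
11 | 1-bromo-3-methoxy-2-{(1S)-1-[5-methoxy-4-(triisopropylsilyloxy)naphthalen-1-yl]prop-2-en-1-yl}benzene | COc1cccc(Br)c1[C@@H](C=C)c1ccc(O[Si](C(C)C)(C(C)C)C(C)C)c2c(OC)cccc12 | intermediate
12 | 2-{(3S)-3-(2-bromo-6-methoxyphenyl)-3-[5-methoxy-4-(triisopropylsilyloxy)naphthalen-1-yl]propyl}-1,3,2-benzodioxaborole | COc1cccc(Br)c1[C@@H](CCB1Oc2ccccc2O1)c1ccc(O[Si](C(C)C)(C(C)C)C(C)C)c2c(OC)cccc12 | intermediate
13 | (−)-pinanediol {(3S)-3-(2-bromo-6-methoxyphenyl)-3-[5-methoxy-4-(triisopropylsilyloxy)naphthalen-1-yl]propyl}boronate | COc1cccc(Br)c1[C@@H](CCB1O[C@H]2C[C@H]3C[C@H](C3(C)C)[C@@]2(C)O1)c1ccc(O[Si](C(C)C)(C(C)C)C(C)C)c2c(OC)cccc12 | intermediate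
14 | lithium dichloromethyl borate formed from 13 and LiCHCl2 | COc1cccc(Br)c1[C@@H](CC[B-]1(C(Cl)Cl)O[C@H]2C[C@H]3C[C@H](C3(C)C)[C@@]2(C)O1)c1ccc(O[Si](C(C)C)(C(C)C)C(C)C)c2c(OC)cccc12.[Li+] | intermediate
15 | (−)-pinanediol {(1R,4S)-4-(2-bromo-6-methoxyphenyl)-1-chloro-4-[5-methoxy-4-(triisopropylsilyloxy)naphthalen-1-yl]butyl}boronate | COc1cccc(Br)c1[C@@H](CC[C@H](Cl)B1O[C@H]2C[C@H]3C[C@H](C3(C)C)[C@@]2(C)O1)c1ccc(O[Si](C(C)C)(C(C)C)C(C)C)c2c(OC)cccc12 | intermediate
16 | aryllithium of 15 (lithium at C8a in place of bromine; 1R,4S) | COc1cccc([Li])c1[C@@H](CC[C@H](Cl)B1O[C@H]2C[C@H]3C[C@H](C3(C)C)[C@@]2(C)O1)c1ccc(O[Si](C(C)C)(C(C)C)C(C)C)c2c(OC)cccc12 | intermediate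
17 | lithium cyclic borate (7-membered ring; boron bonded to C8a and to C1; 1R,4S) | COc1cccc2c1[C@@H](CC[C@H](Cl)[B-]21O[C@H]3C[C@H]4C[C@H](C4(C)C)[C@@]3(C)O1)c1ccc(O[Si](C(C)C)(C(C)C)C(C)C)c3c(OC)cccc13.[Li+] | intermediate
18 | (−)-pinanediol {(1S,4S)-5-methoxy-4-[5-methoxy-4-(triisopropylsilyloxy)naphthalen-1-yl]-1,2,3,4-tetrahydronaphthalen-1-yl}boronate | COc1cccc2c1[C@H](c1ccc(O[Si](C(C)C)(C(C)C)C(C)C)c3c(OC)cccc13)CC[C@@H]2B1O[C@H]2C[C@H]3C[C@H](C3(C)C)[C@@]2(C)O1 | intermediate
19 | (1S,4S)-5-methoxy-4-[5-methoxy-4-(triisopropylsilyloxy)naphthalen-1-yl]-1,2,3,4-tetrahydronaphthalen-1-ol | COc1cccc2c1[C@H](c1ccc(O[Si](C(C)C)(C(C)C)C(C)C)c3c(OC)cccc13)CC[C@@H]2O | intermediate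
20 | (1S,4S)-4-(4-hydroxy-5-methoxynaphthalen-1-yl)-5-methoxy-1,2,3,4-tetrahydronaphthalen-1-ol | COc1cccc2c1[C@H](c1ccc(O)c3c(OC)cccc13)CC[C@@H]2O | target

**Step count and risks**

Total step count: 11. Longest linear sequence: 11 steps (1 to 20; 5 is bought and enters in step 4).

Steps most likely to fail:

Step 10 (proposed new method). Addition of t-BuLi to boron, intermolecular borate formation or an incomplete 1,2-shift could compete with the exchange and ring contraction. The fallback sets out from 15 and comes back at 19 with known chemistry. Oxidation of 15 with NaBO3·4H2O in THF/water should give, through the α-chloro alcohol, the aldehyde (4S)-4-(2-bromo-6-methoxyphenyl)-4-[5-methoxy-4-(triisopropylsilyloxy)naphthalen-1-yl]butanal F1. Pinnick oxidation (NaClO2, NaH2PO4, 2-methyl-2-butene) should give the acid (4S)-4-(2-bromo-6-methoxyphenyl)-4-[5-methoxy-4-(triisopropylsilyloxy)naphthalen-1-yl]butanoic acid F2. Parham cyclization of its lithium salt (n-BuLi, 2.2 equiv, THF, −100 °C) should close the same C8a–C1 bond and give the tetralone (4S)-5-methoxy-4-[5-methoxy-4-(triisopropylsilyloxy)naphthalen-1-yl]-3,4-dihydronaphthalen-1(2H)-one F3. Asymmetric transfer hydrogenation with RuCl(p-cymene)[(S,S)-TsDPEN] in HCO2H/Et3N should then give the (1S)-alcohol 19, with hydride delivery anti to the pseudoaxial C4 aryl group working in the same direction.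

Step 6. Slow addition to the hindered quinone methide (flanked by bromine and the peri hydrogen of the naphthalene) or an uncatalysed SN1 background reaction of the strongly stabilised benzhydryl cation could erode facial selectivity. The fallback sets out from 8 and comes back at 10. Vinylmagnesium bromide (3 equiv, THF, 0 °C to 60 °C) deprotonates the phenol, the magnesium phenoxide expels methoxide, and the second equivalent adds to the quinone methide to give the racemic phenol 3-bromo-2-{1-[5-methoxy-4-(triisopropylsilyloxy)naphthalen-1-yl]prop-2-en-1-yl}phenol F4. Its enantiomers are separated by preparative chromatography on a chiral stationary phase, and the (S)-enantiomer is 10.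

Step 2. Loss of regioselectivity (cleavage of the C5 ether or of both ethers) or thiolate addition and condensation at the aldehyde could occur. The fallback sets out from 1 and comes back at 4. BCl3 (1 equiv, CH2Cl2, −78 °C to 0 °C) should cleave one of the two equivalent peri ethers through a boron chelate and give 8-methoxynaphthalen-1-ol F5. NBS in MeCN at 0 °C should brominate para to the free hydroxyl and give 4-bromo-8-methoxynaphthalen-1-ol F6. TIPSOTf and 2,6-lutidine should give (4-bromo-8-methoxynaphthalen-1-yl)oxy-triisopropylsilane F7. Bromine–lithium exchange (n-BuLi, THF, −78 °C) and quenching with DMF should return aldehyde 4.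

**Further compounds**

F1 | step 10 | (4S)-4-(2-bromo-6-methoxyphenyl)-4-[5-methoxy-4-(triisopropylsilyloxy)naphthalen-1-yl]butanal | COc1cccc(Br)c1[C@@H](CCC=O)c1ccc(O[Si](C(C)C)(C(C)C)C(C)C)c2c(OC)cccc12
F2 | step 10 | (4S)-4-(2-bromo-6-methoxyphenyl)-4-[5-methoxy-4-(triisopropylsilyloxy)naphthalen-1-yl]butanoic acid | COc1cccc(Br)c1[C@@H](CCC(=O)O)c1ccc(O[Si](C(C)C)(C(C)C)C(C)C)c2c(OC)cccc12
F3 | step 10 | (4S)-5-methoxy-4-[5-methoxy-4-(triisopropylsilyloxy)naphthalen-1-yl]-3,4-dihydronaphthalen-1(2H)-one | COc1cccc2c1[C@H](c1ccc(O[Si](C(C)C)(C(C)C)C(C)C)c3c(OC)cccc13)CCC2=O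
F4 | step 6 | racemic 3-bromo-2-{1-[5-methoxy-4-(triisopropylsilyloxy)naphthalen-1-yl]prop-2-en-1-yl}phenol | Oc1cccc(Br)c1C(C=C)c1ccc(O[Si](C(C)C)(C(C)C)C(C)C)c2c(OC)cccc12
F5 | step 2 | 8-methoxynaphthalen-1-ol | COc1cccc2cccc(O)c12
F6 | step 2 | 4-bromo-8-methoxynaphthalen-1-ol | COc1cccc2c(Br)ccc(O)c12
F7 | step 2 | (4-bromo-8-methoxynaphthalen-1-yl)oxy-triisopropylsilane | COc1cccc2c(Br)ccc(O[Si](C(C)C)(C(C)C)C(C)C)c12
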